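**Assumption:** in step 4 the antipode of the chiral counter-anion that gives the (2R) acetate is found by running both antipodes once and correlating the product with material from the known-chemistry fallback. Descriptors (2R,8S) are read from the target SMILES.

## Retrosynthetic overview

1. 14 ⇒ 11: the phenolic C–O bond is made last, by meta C–H borylation/oxidation of a 3-methoxyphenyl ring, so the phenol never needs protection.
2. 11 ⇒ 9 + AcOH: the C2–OAc bond is the key bond, formed by a new enantioselective anti-Markovnikov hydroacetoxylation of an (E)-β-alkylstyrene. It sets C2 and puts the acetate only on C2, so C8–OH stays free.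
3. 9 ⇒ 7 + 3-methoxystyrene by cross-metathesis.
4. 7 ⇒ (S)-epichlorohydrin + BuMgCl + hex-5-enylMgBr by two Cu-catalysed epoxide openings; the C8–O stereocentre comes from the chiral pool.
5. No ring is formed in the route; the benzene ring is bought.

## Route

**Step 1**
Reactants: 1 (S)-epichlorohydrin; 2 n-butylmagnesium chloride
Product: 4 (S)-1,2-epoxyheptane [(S)-2-pentyloxirane], via (S)-1-chloroheptan-2-ol 3 (not isolated)
Conditions: 2 (1.2 equiv), CuI (5 mol%), THF, −40 → 0 °C; aq NH4Cl; crude 3, powdered NaOH, Et2O, rt; distil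
Reagents that add atoms: n-butylmagnesium chloride (2), CCCC[Mg]Cl
Why: Cu-catalysed Grignard opening at the epoxide CH2 followed by intramolecular Williamson closure onto CH2Cl (epoxide transposition) never breaks the C–O bond at the stereocentre, so (S)-epichlorohydrin gives (S)-2-pentyloxirane.

**Step 2**
Reactants: 4 (S)-1,2-epoxyheptane; 5 6-bromohex-1-ene
Product: 7 (6S)-tridec-12-en-6-ol, via hex-5-enylmagnesium bromide 6 (not isolated)
Conditions: 5, Mg, THF, rt; then CuI (10 mol%), 4, THF, −30 → 0 °C; aq NH4Cl
Reagents that add atoms: 6-bromohex-1-ene (5, as its Grignard reagent 6), C=CCCCCBr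
Why: Cu-catalysed SN2 opening of the terminal epoxide at CH2 by the primary Grignard reagent leaves the C–O stereocentre untouched, so (S) is carried into C8 of the target.

**Step 3**
Reactants: 7 (6S)-tridec-12-en-6-ol; 8 3-methoxystyrene
Product: 9 (6S,12E)-13-(3-methoxyphenyl)tridec-12-en-6-ol
Conditions: 8 (3 equiv), Grubbs II (3 mol%), CH2Cl2, 40 °C
Reagents that add atoms: 3-methoxystyrene (8), C=Cc1cccc(OC)c1
Why: Ru-catalysed olefin cross-metathesis of a terminal alkene with excess styrene gives the (E)-β-alkylstyrene with loss of ethene; the free OH is tolerated and C8 is remote.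

**Step 4**
Reactants: 9 (6S,12E)-13-(3-methoxyphenyl)tridec-12-en-6-ol; 10 acetic acid
Product: 11 (2R,8S)-8-hydroxy-1-(3-methoxyphenyl)tridecan-2-yl acetate
Conditions: 10 (10 equiv), [9-mesityl-3,6-di-tert-butyl-10-phenylacridinium]+ [confined BINOL-derived imidodiphosphorimidate (IDPi)]− chiral ion pair (5 mol%, antipode giving 2R), PhSSPh (10 mol%), CHCl3, 450 nm LEDs, −30 °C
Reagents that add atoms: acetic acid (10), CC(=O)O
Why: Proposed new method: enantioselective anti-Markovnikov hydroacetoxylation through a chiral-anion-paired alkene radical cation — the excited acridinium oxidises the styrene to its radical cation, which in the non-polar medium can only pair with the IDPi anion (the sole anion present), acetic acid hydrogen-bonded to that anion adds to one face of C2 (the site that leaves the benzylic radical), and thiol H-atom transfer to C1 with proton return by thiolate closes the cycle, so the C2–O bond and the (R) centre are made in one catalyst-controlled event while the remote C8 centre is untouched; the closest known reaction types are the racemic acridinium/thiol photoredox anti-Markovnikov addition of carboxylic acids to β-alkylstyrenes and chiral-counteranion-directed radical-cation cycloadditions.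

**Step 5**
Reactants: 11 (2R,8S)-8-hydroxy-1-(3-methoxyphenyl)tridecan-2-yl acetate; 12 bis(pinacolato)diboron
Product: 14 (2R,8S)-8-hydroxy-1-(3-hydroxy-5-methoxyphenyl)tridecan-2-yl acetate, via aryl boronate O-Bpin ester 13 (not isolated)
Conditions: [Ir(OMe)(cod)]2 (1.5 mol%), dtbpy (3 mol%), 12 (1.5 equiv), HBpin (10 mol%), THF, 80 °C; then Oxone, acetone/H2O, rt, 10 min
Reagents that add atoms: bis(pinacolato)diboron (12, boron only in 13), CC1(C)OB(OC1(C)C)B1OC(C)(C)C(C)(C)O1; Oxone (potassium peroxymonosulfate), [K+].[O-]S(=O)(=O)OO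
Why: Sterically controlled Ir-catalysed aromatic C–H borylation reaches only C5, the one ring C–H with no ortho substituent, while C8–OH is masked in situ as its O–Bpin ester, and Oxone then turns C–B into C–OH by 1,2-aryl migration and hydrolyses the borate ester, leaving the acetate and both stereocentres untouched.

## Compound list

1 | (S)-epichlorohydrin [(S)-2-(chloromethyl)oxirane] | ClC[C@@H]1CO1 | starting material
2 | n-butylmagnesium chloride | CCCC[Mg]Cl | starting material
3 | (S)-1-chloroheptan-2-ol | CCCCC[C@H](O)CCl | intermediate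
4 | (S)-1,2-epoxyheptane [(S)-2-pentyloxirane] | CCCCC[C@H]1CO1 | intermediate
5 | 6-bromohex-1-ene | C=CCCCCBr | starting material
6 | hex-5-enylmagnesium bromide | C=CCCCC[Mg]Br | intermediate
7 | (6S)-tridec-12-en-6-ol | CCCCC[C@H](O)CCCCCC=C | intermediate
8 | 3-methoxystyrene (1-ethenyl-3-methoxybenzene) | C=Cc1cccc(OC)c1 | starting material
9 | (6S,12E)-13-(3-methoxyphenyl)tridec-12-en-6-ol | CCCCC[C@H](O)CCCCC/C=C/c1cccc(OC)c1 | intermediate
10 | acetic acid | CC(=O)O | starting material
11 | (2R,8S)-8-hydroxy-1-(3-methoxyphenyl)tridecan-2-yl acetate | CCCCC[C@H](O)CCCCC[C@H](Cc1cccc(OC)c1)OC(C)=O | intermediate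
12 | bis(pinacolato)diboron | CC1(C)OB(OC1(C)C)B1OC(C)(C)C(C)(C)O1 | starting material
13 | (2R,8S)-1-[3-methoxy-5-(4,4,5,5-tetramethyl-1,3,2-dioxaborolan-2-yl)phenyl]-8-[(4,4,5,5-tetramethyl-1,3,2-dioxaborolan-2-yl)oxy]tridecan-2-yl acetate | CCCCC[C@H](OB1OC(C)(C)C(C)(C)O1)CCCCC[C@H](Cc1cc(B2OC(C)(C)C(C)(C)O2)cc(OC)c1)OC(C)=O | intermediate
14 | (2R,8S)-8-hydroxy-1-(3-hydroxy-5-methoxyphenyl)tridecan-2-yl acetate | CCCCC[C@H](O)CCCCC[C@H](Cc1cc(O)cc(OC)c1)OC(C)=O | target

## Step count and risks

Total step count: 5. Longest linear sequence: 5 (1 → 4 → 7 → 9 → 11 → 14).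

**Step 4 (the proposed new reaction) is the most likely to fail.** The risks are low enantioselectivity from a loosely paired radical cation, ether formation by the C8–OH of a second molecule, and oxidation of the product arene. The fallback uses known chemistry only, sets out from 9 and comes back at 11. TBSCl and imidazole in DMF give tert-butyl{[(6S,12E)-13-(3-methoxyphenyl)tridec-12-en-6-yl]oxy}dimethylsilane F1. Shi epoxidation (D-fructose-derived ketone, Oxone, K2CO3 buffer, MeCN/dimethoxymethane, 0 °C) gives the trans-epoxide tert-butyl({(6S)-11-[(2R,3R)-3-(3-methoxyphenyl)oxiran-2-yl]undecan-6-yl}oxy)dimethylsilane F2, which sets C2 through a C–O bond. H2 over Pd/C in EtOAc cleaves only the benzylic C–O bond and gives (2R,8S)-8-[(tert-butyldimethylsilyl)oxy]-1-(3-methoxyphenyl)tridecan-2-ol F3. Ac2O, DMAP and pyridine give (2R,8S)-8-[(tert-butyldimethylsilyl)oxy]-1-(3-methoxyphenyl)tridecan-2-yl acetate F4. HF·pyridine in THF removes the silyl group and returns 11.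

**Step 5 is the second risk.** Minor borylation ortho to OMe, catalyst inhibition by the alcohol, or over-oxidation by Oxone could lower the yield. The fallback sets out from 7 and comes back at 14, carrying the phenol oxygen in from the start as a benzyl ether. Commercial 3-bromo-5-methoxyphenol with BnBr and K2CO3 in DMF gives 1-(benzyloxy)-3-bromo-5-methoxybenzene F5. Suzuki–Miyaura vinylation (potassium vinyltrifluoroborate, PdCl2(dppf), Cs2CO3, THF/H2O) gives 1-(benzyloxy)-3-ethenyl-5-methoxybenzene F6. Cross-metathesis with 7 under the step 3 conditions gives (6S,12E)-13-[3-(benzyloxy)-5-methoxyphenyl]tridec-12-en-6-ol F7. The step 4 hydroacetoxylation gives (2R,8S)-1-[3-(benzyloxy)-5-methoxyphenyl]-8-hydroxytridecan-2-yl acetate F8. H2 over Pd/C in EtOAc removes the benzyl group and gives 14.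

**Step 3 is the third risk.** Homodimers, double-bond migration in 7, or incomplete E selectivity could complicate it. The fallback sets out from 7 and comes back at 9 by a different C–C bond-forming reaction: an oxidative boron-Heck arylation of 7 with 3-methoxyphenylboronic acid (Pd(IiPr)(OTs)2, Cu(OTf)2, O2, DMA), which is (E)-styrenyl-selective on unbiased 1-alkenes and tolerates free alcohols. No new compound is made on this path (F0).

## Further compounds

F0 | step 3 | none | none
F1 | step 4 | tert-butyl{[(6S,12E)-13-(3-methoxyphenyl)tridec-12-en-6-yl]oxy}dimethylsilane | CCCCC[C@H](O[Si](C)(C)C(C)(C)C)CCCCC/C=C/c1cccc(OC)c1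
F2 | step 4 | tert-butyl({(6S)-11-[(2R,3R)-3-(3-methoxyphenyl)oxiran-2-yl]undecan-6-yl}oxy)dimethylsilane | CCCCC[C@H](O[Si](C)(C)C(C)(C)C)CCCCC[C@H]1O[C@@H]1c1cccc(OC)c1
F3 | step 4 | (2R,8S)-8-[(tert-butyldimethylsilyl)oxy]-1-(3-methoxyphenyl)tridecan-2-ol | CCCCC[C@H](O[Si](C)(C)C(C)(C)C)CCCCC[C@H](Cc1cccc(OC)c1)O
F4 | step 4 | (2R,8S)-8-[(tert-butyldimethylsilyl)oxy]-1-(3-methoxyphenyl)tridecan-2-yl acetate | CCCCC[C@H](O[Si](C)(C)C(C)(C)C)CCCCC[C@H](Cc1cccc(OC)c1)OC(C)=O
F5 | step 5 | 1-(benzyloxy)-3-bromo-5-methoxybenzene | COc1cc(Br)cc(OCc2ccccc2)c1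
F6 | step 5 | 1-(benzyloxy)-3-ethenyl-5-methoxybenzene | C=Cc1cc(OC)cc(OCc2ccccc2)c1
F7 | step 5 | (6S,12E)-13-[3-(benzyloxy)-5-methoxyphenyl]tridec-12-en-6-ol | CCCCC[C@H](O)CCCCC/C=C/c1cc(OC)cc(OCc2ccccc2)c1
F8 | step 5 | (2R,8S)-1-[3-(benzyloxy)-5-methoxyphenyl]-8-hydroxytridecan-2-yl acetate | CCCCC[C@H](O)CCCCC[C@H](Cc1cc(OC)cc(OCc2ccccc2)c1)OC(C)=O
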